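## Retrosynthetic overview

1. The target is opened at its two ester C–O bonds (O15 methyl succinate, O19 isovalerate) and at the C2 carbinol, which comes last from a 2-ketone by an equatorial-selective electron-transfer reduction.
2. The C19–O bond, and with it the C4 stereocentre, comes from a C19–H oxygenation directed by an axial 2β-silyloxy group (silylation, then oxidation); this is the new step.
3. The C2–O bond comes from C–H oxygenation of the ring A methylene of a sclareol-derived ketol; the 13E-enoate comes from a Horner–Wadsworth–Emmons reaction and the 7-ene from dehydration of the 8α-carbinol.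
4. The ketol comes from (−)-sclareol by oxidative loss of C14 and C15.
5. Ring order: rings A and B, with C5, C9 and C10, are taken intact from sclareol; no carbocycle is built, only a transient oxasilinane on ring A.

Assumption: the SMILES is read as the normal (non-ent) labdane with 5α-H, 9α-H, 10β-CH3 (C20), 4α-CH3 (C18), 4β-CH2O (C19) and 2α-OH; a one-pot sequence counts as one step.

## Route

Step 1
Reactants: 1 (−)-sclareol (labd-14-ene-8α,13R-diol)
Product: 2 8α-hydroxy-14,15-dinorlabdan-13-one
Conditions: KMnO4, acetone/H2O, 0 °C → rt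
Reagents that add atoms: none
Why: Known permanganate degradation of the vinyl carbinol (dihydroxylation, glycol cleavage, oxidative decarboxylation) removes C14 and C15 and leaves the methyl ketone, with no ring stereocentre touched.

Step 2
Reactants: 2 8α-hydroxy-14,15-dinorlabdan-13-one
Product: 3 8α-hydroxy-14,15-dinorlabdane-2,13-dione
Conditions: quinuclidine, Me4NBF4, HFIP, MeCN, O2, RVC anode, Ni cathode, constant current, rt
Reagents that add atoms: dioxygen, O=O
Why: Quinuclidine-mediated electrochemical C–H oxygenation (aminium-radical hydrogen abstraction, O2 trapping) should attack C2, the most electron-rich and least hindered methylene, as it does in sclareolide, because ring B and the side chain are deactivated by the 8-hydroxyl and the 13-carbonyl; the product is a ketone, so no stereocentre is set yet.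

Step 3
Reactants: 3 8α-hydroxy-14,15-dinorlabdane-2,13-dione; 4 triethyl phosphonoacetate
Product: 5 ethyl (13E)-8α-hydroxy-2-oxolabd-13-en-15-oate
Conditions: 4, NaH (anion preformed, no excess base), THF, 0 → 60 °C
Reagents that add atoms: triethyl phosphonoacetate, CCOC(=O)CP(=O)(OCC)OCC
Why: Horner–Wadsworth–Emmons olefination takes place at the unhindered methyl ketone (the ring A ketone is shielded by the syn-axial C19 and C20 methyls) and gives mainly the E-enoate, the Z isomer being removed by chromatography.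

Step 4
Reactants: 5 ethyl (13E)-8α-hydroxy-2-oxolabd-13-en-15-oate
Product: 6 ethyl (13E)-2-oxolabda-7,13-dien-15-oate
Conditions: Burgess reagent, toluene, 50 °C
Reagents that add atoms: none
Why: Burgess dehydration (syn elimination through the tertiary sulfamate ion pair) should remove the accessible cis 7α-hydrogen to give the trisubstituted 7-ene as main isomer, the 8(17)- and 8-enes being separated on AgNO3-impregnated silica; the electron-poor 13-ene cannot trap the C8 cation.

Step 5
Reactants: 6 ethyl (13E)-2-oxolabda-7,13-dien-15-oate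
Product: 9 ethyl (13E)-2β,19-dihydroxylabda-7,13-dien-15-oate, via 2β-diethylsilyl ether 7 (not isolated), via C19-oxasilinane 8 (not isolated)
Conditions: Et2SiH2, [Ir(cod)OMe]2 (cat.), THF, rt; then [Rh(cod)Cl]2/DTBM-SEGPHOS (cat., using the enantiomer that gives the C19-oxasilinane 8), norbornene, THF, 100 °C; then H2O2, KHCO3, KF, THF/EtOH, 50 °C
Reagents that add atoms: hydrogen peroxide, OO (the C19 oxygen); diethylsilane, CC[SiH2]CC (silicon and ethyl groups, kept only in 7 and 8)
Why: Proposed new method: a catalyst-controlled choice between the two syn-axial methyls C19 and C20 in an oxygen-directed δ-C–H silylation; the Ir hydride adds to the open α-face of the C2 ketone, so the O–SiEt2H group is axial (2β), about 2.5 Å from C19 and C20 and out of reach of the equatorial C18; the Rh–silyl species then inserts into a C19–H bond through a seven-membered rhodacycle and closes a chair oxasilinane while norbornene takes up H2; the bulky C2-symmetric bisphosphine is meant to disfavour the ring-fusion methyl C20, which is wedged against ring B and the C9 side chain (the ligand antipode is the mismatched control); Tamao–Fleming oxidation converts C19–Si into C19–OH with retention, fixing C4 as 4β-CH2OH/4α-CH3; the closest known reaction type is the Ir- or Rh-catalysed intramolecular silylation of methyl C–H bonds of (hydrido)silyl ethers with oxidation to 1,3- or 1,4-diols, which has not been used to tell apart two 1,3-diaxial methyl groups.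

Step 6
Reactants: 9 ethyl (13E)-2β,19-dihydroxylabda-7,13-dien-15-oate
Product: 10 (13E)-labda-7,13-diene-2β,15,19-triol
Conditions: iBu2AlH, CH2Cl2, −78 → 0 °C; aq. potassium sodium tartrate (KNaC4H4O6)
Reagents that add atoms: none
Why: 1,2-Reduction of the enoate by the aluminium hydride gives the E-allylic alcohol and leaves the isolated alkenes and all stereocentres untouched.

Step 7
Reactants: 10 (13E)-labda-7,13-diene-2β,15,19-triol; 11 methyl 4-chloro-4-oxobutanoate; 12 3-methylbutanoyl chloride
Product: 14 methyl (13E)-2β-hydroxy-19-(3-methylbutanoyloxy)labda-7,13-dien-15-yl butanedioate, via 15-monosuccinate 13 (not isolated)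
Conditions: 11 (1.05 equiv), pyridine, CH2Cl2, −20 °C; then 12 (1.3 equiv), DMAP (cat.), 0 °C → rt
Reagents that add atoms: methyl 4-chloro-4-oxobutanoate, COC(=O)CCC(=O)Cl; 3-methylbutanoyl chloride, CC(C)CC(=O)Cl
Why: Sequential acylation follows steric rank: the unhindered allylic primary 15-OH reacts first in the cold, the neopentyl primary 19-OH next under DMAP catalysis, and the axial 2β-OH, flanked by two syn-axial groups like a steroid 11β-hydroxyl, stays free.

Step 8
Reactants: 14 methyl (13E)-2β-hydroxy-19-(3-methylbutanoyloxy)labda-7,13-dien-15-yl butanedioate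
Product: 15 methyl (13E)-19-(3-methylbutanoyloxy)-2-oxolabda-7,13-dien-15-yl butanedioate
Conditions: Dess–Martin periodinane, CH2Cl2, rt
Reagents that add atoms: none
Why: Dess–Martin oxidation of the strained axial carbinol is fast (relief of 1,3-diaxial strain) and spares esters and alkenes.

Step 9
Reactants: 15 methyl (13E)-19-(3-methylbutanoyloxy)-2-oxolabda-7,13-dien-15-yl butanedioate
Product: 16 methyl (13E)-2α-hydroxy-19-(3-methylbutanoyloxy)labda-7,13-dien-15-yl butanedioate (CNP0118741.1)
Conditions: SmI2, H2O, THF, 0 °C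
Reagents that add atoms: none
Why: Single-electron (dissolving-metal type) ketone reduction should give the thermodynamic alcohol, because the samarium ketyl/carbanion holds its bulky O–Sm group equatorial and is protonated axially by water, so the hydroxyl ends 2α, whereas hydride reagents attack the open α-face and would return 14; esters, the allylic ester and isolated alkenes are inert to SmI2/H2O without amine.

## Compound list

1 | (−)-sclareol, labd-14-ene-8α,13R-diol | C=C[C@](C)(O)CC[C@H]1[C@](C)(O)CC[C@H]2C(C)(C)CCC[C@]12C | starting material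
2 | 8α-hydroxy-14,15-dinorlabdan-13-one | CC(=O)CC[C@H]1[C@](C)(O)CC[C@H]2C(C)(C)CCC[C@]12C | intermediate
3 | 8α-hydroxy-14,15-dinorlabdane-2,13-dione | CC(=O)CC[C@H]1[C@](C)(O)CC[C@H]2C(C)(C)CC(=O)C[C@]12C | intermediate
4 | triethyl phosphonoacetate | CCOC(=O)CP(=O)(OCC)OCC | starting material
5 | ethyl (13E)-8α-hydroxy-2-oxolabd-13-en-15-oate | CCOC(=O)/C=C(\C)CC[C@H]1[C@](C)(O)CC[C@H]2C(C)(C)CC(=O)C[C@]12C | intermediate
6 | ethyl (13E)-2-oxolabda-7,13-dien-15-oate | CCOC(=O)/C=C(\C)CC[C@H]1C(C)=CC[C@H]2C(C)(C)CC(=O)C[C@]12C | intermediate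
7 | ethyl (13E)-2β-(diethylsilyloxy)labda-7,13-dien-15-oate (axial O–SiHEt2) | CCOC(=O)/C=C(\C)CC[C@H]1C(C)=CC[C@H]2C(C)(C)C[C@@H](O[SiH](CC)CC)C[C@]12C | intermediate
8 | ethyl (13E)-2β,19-(diethylsilanediyloxy)labda-7,13-dien-15-oate (six-membered ring O on C2β–SiEt2–C19H2–C4–C3–C2) | CCOC(=O)/C=C(\C)CC[C@H]1C(C)=CC[C@H]2[C@]3(C)C[C@@H](O[Si](CC)(CC)C3)C[C@]12C | intermediate
9 | ethyl (13E)-2β,19-dihydroxylabda-7,13-dien-15-oate | CCOC(=O)/C=C(\C)CC[C@H]1C(C)=CC[C@H]2[C@@](C)(CO)C[C@@H](O)C[C@]12C | intermediate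
10 | (13E)-labda-7,13-diene-2β,15,19-triol | OC/C=C(\C)CC[C@H]1C(C)=CC[C@H]2[C@@](C)(CO)C[C@@H](O)C[C@]12C | intermediate
11 | methyl 4-chloro-4-oxobutanoate | COC(=O)CCC(=O)Cl | starting material
12 | 3-methylbutanoyl chloride | CC(C)CC(=O)Cl | starting material
13 | methyl (13E)-2β,19-dihydroxylabda-7,13-dien-15-yl butanedioate | COC(=O)CCC(=O)OC/C=C(\C)CC[C@H]1C(C)=CC[C@H]2[C@@](C)(CO)C[C@@H](O)C[C@]12C | intermediate
14 | methyl (13E)-2β-hydroxy-19-(3-methylbutanoyloxy)labda-7,13-dien-15-yl butanedioate | COC(=O)CCC(=O)OC/C=C(\C)CC[C@H]1C(C)=CC[C@H]2[C@@](C)(COC(=O)CC(C)C)C[C@@H](O)C[C@]12C | intermediate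
15 | methyl (13E)-19-(3-methylbutanoyloxy)-2-oxolabda-7,13-dien-15-yl butanedioate | COC(=O)CCC(=O)OC/C=C(\C)CC[C@H]1C(C)=CC[C@H]2[C@@](C)(COC(=O)CC(C)C)CC(=O)C[C@]12C | intermediate
16 | methyl (13E)-2α-hydroxy-19-(3-methylbutanoyloxy)labda-7,13-dien-15-yl butanedioate | COC(=O)CCC(=O)OC/C=C(\C)CC[C@H]1C(C)=CC[C@H]2[C@@](C)(COC(=O)CC(C)C)C[C@H](O)C[C@]12C | target

## Step count and risks

Total steps: 9. Longest linear sequence: 9 steps, from sclareol 1.

**Step 5 (new method).** The risks are C20 instead of C19 silylation and hydrosilylation of the enoate. The fallback uses known chemistry, sets out from 6 and comes back at 9. NaBH4 in MeOH reduces the ketone from the α-face to ethyl (13E)-2β-hydroxylabda-7,13-dien-15-oate F1. NOCl/pyridine gives the nitrite ester ethyl (13E)-2β-(nitrosooxy)labda-7,13-dien-15-oate F2. Barton nitrite photolysis (alkoxy radical, 1,5-hydrogen shift from a syn-axial methyl, NO recombination) gives ethyl (13E)-2β-hydroxy-19-(hydroxyimino)labda-7,13-dien-15-oate F3, which must be separated from its C20 isomer. Hydrolysis of the oxime (aq. NaHSO3, then dilute HCl) gives ethyl (13E)-2β-hydroxy-19-oxolabda-7,13-dien-15-oate F4, largely as its 2β,19-hemiacetal, and NaBH4 reduces it to 9.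

**Step 4.** The risk is a mixture of 7-, 8(17)- and 8-enes. The fallback sets out from 5 and comes back at 6. POCl3/pyridine (anti elimination; the equatorial tertiary hydroxyl has only methyl hydrogens antiperiplanar) gives the exocyclic alkene ethyl (13E)-2-oxolabda-8(17),13-dien-15-oate F5. RhCl3·3H2O in hot ethanol then moves the double bond into the ring to give 6.

**Step 9.** The risk is that the reduction gives the 2β-alcohol 14 again. The fallback sets out from 10 and comes back at 16.
- TBSCl/imidazole silylates only the two primary hydroxyls, giving (13E)-15,19-bis(tert-butyldimethylsilyloxy)labda-7,13-dien-2β-ol F6.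
- Dess–Martin oxidation gives (13E)-15,19-bis(tert-butyldimethylsilyloxy)labda-7,13-dien-2-one F7.
- Li in liquid NH3/THF with t-BuOH, the classical route from hindered ketones such as steroid 11-ketones to equatorial alcohols, gives (13E)-15,19-bis(tert-butyldimethylsilyloxy)labda-7,13-dien-2α-ol F8.
- TBAF gives (13E)-labda-7,13-diene-2α,15,19-triol F9.
- Acylation as in step 7, first with 11 at O15 to methyl (13E)-2α,19-dihydroxylabda-7,13-dien-15-yl butanedioate F10, then with 12 at the primary O19 in preference to the secondary 2α-OH, gives 16.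

## Further compounds

F1 | step 5 | ethyl (13E)-2β-hydroxylabda-7,13-dien-15-oate | CCOC(=O)/C=C(\C)CC[C@H]1C(C)=CC[C@H]2C(C)(C)C[C@@H](O)C[C@]12C
F2 | step 5 | ethyl (13E)-2β-(nitrosooxy)labda-7,13-dien-15-oate | CCOC(=O)/C=C(\C)CC[C@H]1C(C)=CC[C@H]2C(C)(C)C[C@@H](ON=O)C[C@]12C
F3 | step 5 | ethyl (13E)-2β-hydroxy-19-(hydroxyimino)labda-7,13-dien-15-oate | CCOC(=O)/C=C(\C)CC[C@H]1C(C)=CC[C@H]2[C@@](C)(C=NO)C[C@@H](O)C[C@]12C
F4 | step 5 | ethyl (13E)-2β-hydroxy-19-oxolabda-7,13-dien-15-oate | CCOC(=O)/C=C(\C)CC[C@H]1C(C)=CC[C@H]2[C@@](C)(C=O)C[C@@H](O)C[C@]12C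
F5 | step 4 | ethyl (13E)-2-oxolabda-8(17),13-dien-15-oate | CCOC(=O)/C=C(\C)CC[C@H]1C(=C)CC[C@H]2C(C)(C)CC(=O)C[C@]12C
F6 | step 9 | (13E)-15,19-bis(tert-butyldimethylsilyloxy)labda-7,13-dien-2β-ol | CC(C)(C)[Si](C)(C)OC/C=C(\C)CC[C@H]1C(C)=CC[C@H]2[C@@](C)(CO[Si](C)(C)C(C)(C)C)C[C@@H](O)C[C@]12C
F7 | step 9 | (13E)-15,19-bis(tert-butyldimethylsilyloxy)labda-7,13-dien-2-one | CC(C)(C)[Si](C)(C)OC/C=C(\C)CC[C@H]1C(C)=CC[C@H]2[C@@](C)(CO[Si](C)(C)C(C)(C)C)CC(=O)C[C@]12C
F8 | step 9 | (13E)-15,19-bis(tert-butyldimethylsilyloxy)labda-7,13-dien-2α-ol | CC(C)(C)[Si](C)(C)OC/C=C(\C)CC[C@H]1C(C)=CC[C@H]2[C@@](C)(CO[Si](C)(C)C(C)(C)C)C[C@H](O)C[C@]12C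
F9 | step 9 | (13E)-labda-7,13-diene-2α,15,19-triol | OC/C=C(\C)CC[C@H]1C(C)=CC[C@H]2[C@@](C)(CO)C[C@H](O)C[C@]12C
F10 | step 9 | methyl (13E)-2α,19-dihydroxylabda-7,13-dien-15-yl butanedioate | COC(=O)CCC(=O)OC/C=C(\C)CC[C@H]1C(C)=CC[C@H]2[C@@](C)(CO)C[C@H](O)C[C@]12C
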